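**Plan**
- Retrosynthesis: ring A is opened last at C1–C10 (enol δ-lactone vinyl ketone 30). Before that come C3–C4 (aldol with acrolein), C13–C16 (ring D), the C19–O–C20 lactone, C4–C5 (Michael), C6–C7 (carbonylation), C10–C20 (dithiane) and C8–C9 with C13–C14 (intramolecular Diels–Alder), back to an aldol of enone 5 with dienal 7.
- Forward: rings C and B form together (step 5); ring B is then dressed with C20, C7 and the C4 propionate; C19 and C20 are tied as a temporary enol lactone; ring D closes (step 14); C4 becomes quaternary (step 15); ring A closes last (step 17).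
- Enabling feature: C19 (on C4) and C20 (on C10) are 1,3-diaxial on the α-face of ring A, and O20 and O3 are 1,5-related through C10–C1–C2–C3. Tied as the six-membered enol lactone C19–O–C20=C10–C5–C4, C10 is the nucleophilic β-carbon of an enol ester and faces C1, the β-carbon of a C3 vinyl ketone.
- Stereochemistry: a boron aldol sets a C10 carbinol that steers the cycloaddition (C8, C9) and is then erased. C10 and C5 come from anti additions, C6 from equilibration, C4 from a lactone-enolate aldol anti to C6, quaternary C10 from the lactone tether, C3 from K-Selectride, C13 from the bridge.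
- Helpers removed later: dithiane, silyl groups, tert-butyl and allyl esters, and the lactone ring itself (the final hydrolysis of the methoxy lactone releases the C19 acid and the C20 aldehyde).

Key step: step 17

Remark: gibberellane numbering (C1–C20) is used for all intermediates; TMS = trimethylsilyl, TBS = tert-butyldimethylsilyl.
Assumption: (−)-Ipc2BCl is taken to give the (R)-aldol 10, and the carbinol is taken to sit cis to H-9 in cycloadduct 11; if either sense is the opposite, (+)-Ipc2BCl is used, since this centre is erased in step 7.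
Assumption: the target is written as the open aldehyde–acid, which is in ring–chain equilibrium with its 19,20-lactol.

Step 1
Reactants: 1 tert-butyl acetoacetate; 2 3-bromo-1-(trimethylsilyl)prop-1-yne
Product: 3 tert-butyl 2-acetyl-5-(trimethylsilyl)pent-4-ynoate (racemic)
Conditions: K2CO3, acetone, reflux
Reagents that add atoms: none
Why: Acetoacetic ester alkylation; the stabilised enolate is C-alkylated once by the propargylic bromide, and the stereocentre is lost in step 2.

Step 2
Reactants: 3 tert-butyl 2-acetyl-5-(trimethylsilyl)pent-4-ynoate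
Product: 5 3-methylidene-6-(trimethylsilyl)hex-5-yn-2-one, via beta-keto acid 4 (not isolated)
Conditions: TFA, CH2Cl2, rt; evaporate; 37% aq CH2O, Et2NH, THF, 0 °C to rt
Reagents that add atoms: formaldehyde, C=O
Why: Acidolysis of the tert-butyl ester followed by a decarboxylative Mannich reaction–elimination, which places the methylidene group (C14) regiospecifically on the former malonic carbon (C8).

Step 3
Reactants: 6 glutaconaldehyde potassium salt
Product: 7 (2E,4E)-5-[(tert-butyldimethylsilyl)oxy]penta-2,4-dienal
Conditions: TBSCl, DMF, 0 °C to rt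
Reagents that add atoms: tert-butyldimethylsilyl chloride, CC(C)(C)[Si](C)(C)Cl
Why: O-Silylation of the dienolate should give the all-trans silyloxy dienal, the E,E geometry being that of the salt.

Step 4
Reactants: 5 3-methylidene-6-(trimethylsilyl)hex-5-yn-2-one; 7 (2E,4E)-5-[(tert-butyldimethylsilyl)oxy]penta-2,4-dienal
Product: 10 (7R,8E,10E)-11-[(tert-butyldimethylsilyl)oxy]-7-hydroxy-4-methylidene-1-(trimethylsilyl)undeca-8,10-dien-1-yn-5-one, via boron enolate 8 (not isolated), via boron aldolate 9 (not isolated)
Conditions: (−)-Ipc2BCl, Et3N, Et2O, 0 °C; 7, −78 to −20 °C; H2O2, MeOH, pH 7 buffer, 0 °C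
Reagents that add atoms: none
Why: Boron-mediated aldol addition of a methyl ketone; only the methyl group can enolise, the diisopinocampheylboron enolate adds 1,2 to the dienal through a closed six-membered transition state, and the chiral ligands on boron set the C10 carbinol (R).

Step 5
Reactants: 10 the (R)-aldol
Product: 11 cis-fused bicycle of ring B (C5, C6, C8, C9, C10) and ring C (C8, C9, C11–C14): C6 ketone, 10β-OH cis to H-9, C11=C12, 13-OTBS trans to the 8-(3-TMS-prop-2-ynyl) group, which is cis to H-9
Conditions: toluene, BHT (cat.), 90 °C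
Reagents that add atoms: none
Why: Intramolecular Diels–Alder reaction of a 1,6,8-nonatrien-3-one; the enone carbonyl in the three-atom tether activates the 2-substituted dienophile and favours the tether-endo transition state that gives the cis-hydrindanone with the new quaternary C8, the carbinol takes the pseudo-equatorial site of the forming five-membered ring so that C8 and C9 follow from C10, and the (E,E)-diene fixes C13.

Step 6
Reactants: 11 the cycloadduct
Product: 12 the same bicycle with the C13 TBS enol ether (C12=C13) and C11 saturated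
Conditions: [Ir(cod)(PMePh2)2]PF6 (2 mol %, activated with H2), THF, rt
Reagents that add atoms: none
Why: Iridium-hydride-catalysed isomerisation of an allyl silyl ether to a silyl enol ether (hydride addition to C11, β-hydride loss from C13 on the face anti to the silyloxy group); it removes the ring-C alkene and masks the C13 ketone without a redox step.

Step 7
Reactants: 12 the β-hydroxy ketone
Product: 14 bicyclic cyclopentenone (C6 ketone, C5=C10), via mesylate 13 (not isolated)
Conditions: MsCl, Et3N (excess), CH2Cl2, 0 °C to rt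
Reagents that add atoms: none
Why: Mesylation and E1cB elimination of the β-mesyloxy ketone; the auxiliary C10 centre is erased and C8 and C9 remain.

Step 8
Reactants: 14 the cyclopentenone; 15 1,3-dithiane
Product: 17 enol triflate (C6–OTf, C5=C6) with a 10β-(1,3-dithian-2-yl) group cis to H-9, via lithium enolate 16 (not isolated)
Conditions: 15, n-BuLi, THF, −30 °C; HMPA, −78 °C; 14; then PhNTf2, −78 to 0 °C
Reagents that add atoms: N-phenylbis(trifluoromethanesulfonimide), O=S(=O)(N(c1ccccc1)S(=O)(=O)C(F)(F)F)C(F)(F)F
Why: 1,4-Addition of 2-lithio-1,3-dithiane (HMPA makes the addition conjugate) on the face of C10 anti to C11 of the cis-fused ring C, followed by O-triflation of the regiodefined enolate (C8 is quaternary, so only C5 can carry the enolate).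

Step 9
Reactants: 17 the enol triflate
Product: 18 allyl cyclopentenecarboxylate (C7 allyl ester on C6, C5=C6)
Conditions: Pd(OAc)2 (5 mol %), dppf, CO (1 atm), allyl alcohol, Et3N, DMF, 50 °C
Reagents that add atoms: carbon monoxide, [C-]#[O+]; allyl alcohol, C=CCO
Why: Palladium-catalysed alkoxycarbonylation of an enol triflate; the silyl alkyne, silyl enol ether and dithiane are inert under these conditions, and no stereocentre is formed.

Step 10
Reactants: 18 the enoate; 19 tert-butyl propanoate
Product: 21 Michael adduct (C5–C4 bond, 5β-H, 6β-CO2allyl, C4 methine as an epimer mixture), via lithium ester enolate 20 (not isolated)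
Conditions: LDA, 19, THF, −78 °C; 18; then t-BuOH, −78 to 0 °C; aq NH4Cl
Reagents that add atoms: none
Why: Michael addition of a lithium ester enolate to a cyclopentene carboxylate; attack at C5 is anti to the dithianyl group on C10 (C4 ends α), and lithium tert-butoxide formed in the quench equilibrates the C6 ester to the trans (6β) arrangement.

Step 11
Reactants: 21 the Michael adduct
Product: 22 C13 ketone with the free propargyl group on C8
Conditions: TBAF, AcOH, THF, 0 °C to rt
Reagents that add atoms: none
Why: Buffered fluoride cleaves the alkynyl-silicon bond and the silyl enol ether in one operation, and the acetic acid protonates the enolate so that no stereocentre is disturbed.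

Step 12
Reactants: 22 the dithiane
Product: 23 C20 aldehyde on C10 (keto aldehyde, tert-butyl and allyl esters intact)
Conditions: MeI, CaCO3, MeCN–H2O (9:1), 45 °C
Reagents that add atoms: water, O
Why: Alkylative hydrolysis of the dithioacetal under buffered conditions, which spare the alkyne and both esters; the C10 methine is epimerisable but becomes sp2 in step 13.

Step 13
Reactants: 23 the keto aldehyde
Product: 25 enol δ-lactone (ring C19–O–C20=C10–C5–C4) fused to ring B, C4 bearing H and CH3, via aldehydo acid 24 (not isolated)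
Conditions: TFA, CH2Cl2, 0 °C to rt; evaporate; Ac2O, NaOAc, 100 °C
Reagents that add atoms: none
Why: Acidolysis of the tert-butyl ester, then enol lactonisation of the δ-aldehydo acid through its lactol acetate; elimination can only run towards C10, and the allyl ester at C7 cannot take part.

Step 14
Reactants: 25 the propargyl ketone
Product: 26 tetracyclic enol lactone with ring D closed (13-OH at the bridgehead, 16-methylidene)
Conditions: SmI2, HMPA, t-BuOH, THF, 0 °C to rt
Reagents that add atoms: none
Why: Ketyl–alkyne reductive cyclisation; the C13 ketyl adds 5-exo-dig to the axial propargyl group to give the bicyclo[3.2.1]octane, C13 is fixed by the bridge, and the only other acceptor in reach (C10 of the enol ester) is fully substituted.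

Step 15
Reactants: 26 the enol lactone; 27 acrolein
Product: 29 aldol adduct with quaternary C4 (CH3 and a 1-hydroxyprop-2-enyl group; C3 carbinol as an epimer mixture), via dilithium alkoxide enolate 28 (not isolated)
Conditions: LDA (2.2 equiv), THF, −78 °C; 27, −78 °C; AcOH quench at −78 °C
Reagents that add atoms: none
Why: Aldol addition of a lactone enolate to acrolein (1,2-addition); the enol-ester α-hydrogen is more acidic than that of the C7 allyl ester, and the aldehyde approaches C4 anti to the C5–C6 bond, so that C3 is trans to C6 on the lactone ring as ring A requires.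

Step 16
Reactants: 29 the allylic alcohol
Product: 30 vinyl ketone (C1=C2–C3=O on C4 of the enol lactone)
Conditions: Dess–Martin periodinane, NaHCO3, CH2Cl2, 0 °C
Reagents that add atoms: none
Why: Dess–Martin oxidation of the secondary allylic alcohol; the tertiary 13-OH cannot be oxidised and the quaternary C4 cannot enolise.

Step 17
Reactants: 30 the vinyl ketone
Product: 32 ring-A-closed 3-ketone with the C19–O–C20 lactone carrying a 20-methoxy group (C20 epimer mixture), via chloro lactone 31 (not isolated)
Conditions: MeAlCl2 (3 equiv), CH2Cl2, −78 to −30 °C; then MeOH, Et3N, −78 °C to rt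
Reagents that add atoms: methanol, CO
Why: Proposed new method: MeAlCl2 chelates the β-keto lactone (oxygens on C3 and C19) and makes C1 of the vinyl ketone strongly electrophilic; C10, the β-carbon of the enol ester C10=C20–O, attacks it to give an acyloxocarbenium ion at C20, which is trapped by chloride and then by methanol. The closest known reaction types are the Mukaiyama–Michael addition of silyl enol ethers, the TiCl4-mediated additions of enol acetates to acetals, and alkylaluminium chloride-promoted cyclisations of alkenes onto enones. Ring A (C10, C1, C2, C3, C4, C5) closes 6-endo-trig at the enone and exo with respect to the enol double bond, forming the 2-oxabicyclo[3.3.1]nonane of the natural lactol. The new quaternary centre C10 is controlled by the tether: with C19 and C20 held in one ring, C1 can only reach the face of C10 syn to the C4–C3 bond, so C20 ends cis to C19 and, with the C4/C5 relationship from step 15, the A/B fusion is trans; the acetal centre C20 is inconsequential. The step needs C-alkylation at C10 rather than reaction of the 16-ene, the allyl ester or the 13-OH: C10 is the only π-nucleophile within a six-membered transition state of C1, the 13-OH is held as its aluminium alkoxide, and MeAlCl2 scavenges protons so that the acid-labile 13-hydroxy-16-ene unit is not exposed to HCl.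

Step 18
Reactants: 32 the 3-ketone
Product: 33 the 3β-alcohol
Conditions: K-Selectride (2.5 equiv), THF, −78 °C; aq NH4Cl
Reagents that add atoms: none
Why: Bulky-hydride reduction of a ring-A ketone locked in a chair; equatorial attack gives the axial 3β-alcohol, and the hindered lactone and allyl ester carbonyls are not reduced at −78 °C.

Step 19
Reactants: 33 the 3β-alcohol
Product: 35 the target (GA23), via methoxy lactone acid 34 (not isolated)
Conditions: Pd(PPh3)4 (cat.), morpholine, THF, rt; concentrate; AcOH–THF–H2O (3:1:1), 40 °C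
Reagents that add atoms: water, O
Why: Tsuji–Trost deallylation frees the C7 acid under neutral conditions, and mild aqueous acid hydrolyses the methoxy lactone to the lactol, which opens to the C19 acid and C20 aldehyde; no base is used, so the 3-hydroxy ester cannot undergo retro-aldol epimerisation.

**Compound list**
1 | tert-butyl acetoacetate | CC(=O)CC(=O)OC(C)(C)C | starting material
2 | 3-bromo-1-(trimethylsilyl)prop-1-yne | C[Si](C)(C)C#CCBr | starting material
3 | tert-butyl 2-acetyl-5-(trimethylsilyl)pent-4-ynoate (racemic) | CC(=O)C(CC#C[Si](C)(C)C)C(=O)OC(C)(C)C | intermediate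
4 | 2-acetyl-5-(trimethylsilyl)pent-4-ynoic acid | CC(=O)C(CC#C[Si](C)(C)C)C(=O)O | intermediate (not isolated)
5 | 3-methylidene-6-(trimethylsilyl)hex-5-yn-2-one | CC(=O)C(=C)CC#C[Si](C)(C)C | intermediate
6 | glutaconaldehyde potassium salt | [K+].[O-]/C=C/C=C/C=O | starting material
7 | (2E,4E)-5-[(tert-butyldimethylsilyl)oxy]penta-2,4-dienal | O=C/C=C/C=C/O[Si](C)(C)C(C)(C)C | intermediate
8 | diisopinocampheylboron enolate of 5 | C=C(CC#C[Si](C)(C)C)C(=C)OB([C@@H]1C[C@@H]2C[C@H]([C@H]1C)C2(C)C)[C@@H]1C[C@@H]2C[C@H]([C@H]1C)C2(C)C | intermediate (not isolated)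
9 | diisopinocampheylboron aldolate of 10 | C=C(CC#C[Si](C)(C)C)C(=O)C[C@@H](OB([C@@H]1C[C@@H]2C[C@H]([C@H]1C)C2(C)C)[C@@H]1C[C@@H]2C[C@H]([C@H]1C)C2(C)C)/C=C/C=C/O[Si](C)(C)C(C)(C)C | intermediate (not isolated)
10 | (7R,8E,10E)-11-[(tert-butyldimethylsilyl)oxy]-7-hydroxy-4-methylidene-1-(trimethylsilyl)undeca-8,10-dien-1-yn-5-one | C=C(CC#C[Si](C)(C)C)C(=O)C[C@@H](O)/C=C/C=C/O[Si](C)(C)C(C)(C)C | intermediate
11 | cis-fused B/C cycloadduct: C6 ketone, 10β-OH, C11=C12, 13-OTBS, 8-(3-TMS-prop-2-ynyl) cis to H-9 | C[Si](C)(C)C#CC[C@]23C[C@@H](O[Si](C)(C)C(C)(C)C)C=C[C@H]2[C@H](O)CC3=O | intermediate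
12 | B/C bicycle with C13 TBS enol ether (C12=C13), 10β-OH, C6 ketone | C[Si](C)(C)C#CC[C@]23CC(O[Si](C)(C)C(C)(C)C)=CC[C@H]2[C@H](O)CC3=O | intermediate
13 | 10-O-mesylate of 12 | C[Si](C)(C)C#CC[C@]23CC(O[Si](C)(C)C(C)(C)C)=CC[C@H]2[C@H](OS(C)(=O)=O)CC3=O | intermediate (not isolated)
14 | B/C bicyclic cyclopentenone (C6 ketone, C5=C10) | C[Si](C)(C)C#CC[C@]23CC(O[Si](C)(C)C(C)(C)C)=CC[C@H]2C=CC3=O | intermediate
15 | 1,3-dithiane | C1CSCSC1 | starting material
16 | lithium enolate after dithiane addition (10β-dithianyl) | C[Si](C)(C)C#CC[C@]23CC(O[Si](C)(C)C(C)(C)C)=CC[C@H]2[C@H](C4SCCCS4)C=C3[O-].[Li+] | intermediate (not isolated)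
17 | enol triflate (C6–OTf, C5=C6), 10β-(1,3-dithian-2-yl) | C[Si](C)(C)C#CC[C@]23CC(O[Si](C)(C)C(C)(C)C)=CC[C@H]2[C@H](C4SCCCS4)C=C3OS(=O)(=O)C(F)(F)F | intermediate
18 | allyl enoate (C7 allyl ester on C6, C5=C6), 10β-dithianyl | C[Si](C)(C)C#CC[C@]23CC(O[Si](C)(C)C(C)(C)C)=CC[C@H]2[C@H](C4SCCCS4)C=C3C(=O)OCC=C | intermediate
19 | tert-butyl propanoate | CCC(=O)OC(C)(C)C | starting material
20 | lithium ester enolate of the Michael adduct | C[Si](C)(C)C#CC[C@]23CC(O[Si](C)(C)C(C)(C)C)=CC[C@H]2[C@H](C4SCCCS4)[C@@H](C(C)C(=O)OC(C)(C)C)C3=C([O-])OCC=C.[Li+] | intermediate (not isolated)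
21 | Michael adduct: 5α-[1-(tert-butoxycarbonyl)ethyl] (C4 epimers), 6β-CO2allyl, 10β-dithianyl | C[Si](C)(C)C#CC[C@]23CC(O[Si](C)(C)C(C)(C)C)=CC[C@H]2[C@H](C4SCCCS4)[C@@H](C(C)C(=O)OC(C)(C)C)[C@@H]3C(=O)OCC=C | intermediate
22 | C13 ketone with free 8-propargyl group, dithiane retained | C#CC[C@]23CC(=O)CC[C@H]2[C@H](C4SCCCS4)[C@@H](C(C)C(=O)OC(C)(C)C)[C@@H]3C(=O)OCC=C | intermediate
23 | keto aldehyde (C20 formyl on C10), tert-butyl and allyl esters | C#CC[C@]23CC(=O)CC[C@H]2[C@H](C=O)[C@@H](C(C)C(=O)OC(C)(C)C)[C@@H]3C(=O)OCC=C | intermediate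
24 | aldehydo acid (C19 acid, C20 aldehyde; drawn open) | C#CC[C@]23CC(=O)CC[C@H]2[C@H](C=O)[C@@H](C(C)C(=O)O)[C@@H]3C(=O)OCC=C | intermediate (not isolated)
25 | enol δ-lactone (C19–O–C20=C10), C13 ketone, 8-propargyl | C#CC[C@]23CC(=O)CC[C@H]2C1=COC(=O)C(C)[C@H]1[C@@H]3C(=O)OCC=C | intermediate
26 | tetracyclic enol lactone, 13-OH, 16-methylidene (C4 epimers) | C=C1C[C@]23C[C@@]1(O)CC[C@H]2C1=COC(=O)C(C)[C@H]1[C@@H]3C(=O)OCC=C | intermediate
27 | acrolein | C=CC=O | starting material
28 | dilithium 13-alkoxide lactone enolate | [Li+].[Li+].C=C1C[C@]23C[C@@]1([O-])CC[C@H]2C1=COC([O-])=C(C)[C@H]1[C@@H]3C(=O)OCC=C | intermediate (not isolated)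
29 | aldol adduct: quaternary C4 with CH3 and CH(OH)CH=CH2 (C3 epimers) | C=C1C[C@]23C[C@@]1(O)CC[C@H]2C1=COC(=O)[C@](C)(C(O)C=C)[C@H]1[C@@H]3C(=O)OCC=C | intermediate
30 | vinyl ketone enol lactone (precursor of ring A) | C=C1C[C@]23C[C@@]1(O)CC[C@H]2C1=COC(=O)[C@](C)(C(=O)C=C)[C@H]1[C@@H]3C(=O)OCC=C | intermediate
31 | 20-chloro-19,20-lactone 3-ketone (present as its chloroaluminium enolate) | C=C1C[C@]23C[C@@]1(O)CC[C@H]2[C@]1(C(Cl)O4)CCC(=O)[C@@](C)(C4=O)[C@H]1[C@@H]3C(=O)OCC=C | intermediate (not isolated)
32 | 20-methoxy-19,20-lactone 3-ketone, 7-allyl ester (C20 epimers) | C=C1C[C@]23C[C@@]1(O)CC[C@H]2[C@]1(C(OC)O4)CCC(=O)[C@@](C)(C4=O)[C@H]1[C@@H]3C(=O)OCC=C | intermediate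
33 | 3β-hydroxy-20-methoxy-19,20-lactone, 7-allyl ester | C=C1C[C@]23C[C@@]1(O)CC[C@H]2[C@]1(C(OC)O4)CC[C@H](O)[C@@](C)(C4=O)[C@H]1[C@@H]3C(=O)OCC=C | intermediate
34 | 3β-hydroxy-20-methoxy-19,20-lactone 7-oic acid | C=C1C[C@]23C[C@@]1(O)CC[C@H]2[C@]1(C(OC)O4)CC[C@H](O)[C@@](C)(C4=O)[C@H]1[C@@H]3C(=O)O | intermediate (not isolated)
35 | GA23 (3β,13-dihydroxy-20-oxo-gibberell-16-ene-7,19-dioic acid) | C=C1C[C@]23C[C@@]1(O)CC[C@H]2[C@]1(C=O)CC[C@H](O)[C@@](C)(C(=O)O)[C@H]1[C@@H]3C(=O)O | target

**Totals**
Total step count: 19. Longest linear sequence: 18 steps (steps 1, 2 and 4–19); step 3 is a one-step branch.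

**Steps most likely to fail**

Step 17 (proposed new method). The enol ester may be too weak a π-nucleophile, so that polymerisation of the vinyl ketone or acid-induced change of the 13-hydroxy-16-ene unit outruns ring closure. The fallback gives up the tether and uses an anionic ring closure of known type. It sets out from 30: sodium allyloxide (allyl alcohol, NaH, THF, −40 °C) opens the enol lactone by acyl transfer to the C19 allyl ester and releases the C10 aldehyde enolate, which closes ring A by an intramolecular Michael addition to the vinyl ketone (the second half of an anionic double-Michael annulation) to give the keto aldehyde diallyl ester F1. Face selection at C10 then rests only on shielding of the α-face by C11. The aldehyde is protected as the dimethyl acetal F2 (HC(OMe)3, PPTS, MeOH), K-Selectride at −78 °C gives the 3β-alcohol F3, and Pd(PPh3)4/morpholine followed by aqueous acetic acid removes both allyl esters and the acetal. The fallback comes back to the route at 35.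

Step 15. The lithium enolate of the enol ester may fragment to a ketene, or the aldolate may transfer the acyl group to give a β-lactone, before the quench. The fallback replaces the lithium enolate by a neutral silyl ketene acetal. It sets out from 26: TMSOTf/Et3N (CH2Cl2, 0 °C) gives the cyclic silyl ketene acetal with a 13-O-TMS ether F4, which undergoes a Mukaiyama aldol addition to acrolein (BF3·OEt2, −78 °C) on the face anti to C6; aqueous work-up removes both silyl groups. The fallback comes back to the route at 29.

Step 10. Conjugate addition at the hindered C5 may lose to 1,2-attack on the allyl ester or to γ-deprotonation at C10. The fallback changes the polarity of activation. It sets out from 18: a Mukaiyama–Michael addition of (E)-1-tert-butoxy-1-(trimethylsilyloxy)prop-1-ene (made from 19) with catalytic Tf2NH in CH2Cl2 at −78 °C gives the silyl ketene acetal adduct F5; hydrolysis on work-up (aq NaHCO3) and equilibration of C6 with catalytic KOt-Bu in THF follow. The fallback comes back to the route at 21.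

**Further compounds**
F1 | step 17 | keto aldehyde diallyl ester (ring A closed, C3 ketone, C20 aldehyde, C19 and C7 allyl esters) | C=C1C[C@]23C[C@@]1(O)CC[C@H]2[C@]1(C=O)CCC(=O)[C@@](C)(C(=O)OCC=C)[C@H]1[C@@H]3C(=O)OCC=C
F2 | step 17 | C20 dimethyl acetal of F1 | C=C1C[C@]23C[C@@]1(O)CC[C@H]2[C@]1(C(OC)OC)CCC(=O)[C@@](C)(C(=O)OCC=C)[C@H]1[C@@H]3C(=O)OCC=C
F3 | step 17 | 3β-alcohol of F2 | C=C1C[C@]23C[C@@]1(O)CC[C@H]2[C@]1(C(OC)OC)CC[C@H](O)[C@@](C)(C(=O)OCC=C)[C@H]1[C@@H]3C(=O)OCC=C
F4 | step 15 | cyclic trimethylsilyl ketene acetal of 26 with 13-O-TMS ether | C=C1C[C@]23C[C@@]1(O[Si](C)(C)C)CC[C@H]2C1=COC(O[Si](C)(C)C)=C(C)[C@H]1[C@@H]3C(=O)OCC=C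
F5 | step 10 | silyl ketene acetal of the Michael adduct (C6=C7(OTMS)(O-allyl)) | C[Si](C)(C)C#CC[C@]23CC(O[Si](C)(C)C(C)(C)C)=CC[C@H]2[C@H](C4SCCCS4)[C@@H](C(C)C(=O)OC(C)(C)C)C3=C(O[Si](C)(C)C)OCC=C
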